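## Structural features

The target is a 2-aryl-2,3-dihydrobenzofuran. Ring A is fused to the dihydrofuran ring through C3a and C7a, and carries a methoxy group at C7 and a 2-(methoxycarbonyl)ethyl chain at C5, para to the ring oxygen O1. C2 bears a 4-hydroxy-3,5-dimethoxyphenyl (syringyl) ring and C3 a hydroxymethyl group (C9). These two adjacent carbons are the only stereocentres, configured (2S,3R), which places the aryl group and the one-carbon branch on opposite faces (trans). The fragile points are these: the O1–C2 bond is a benzylic aryl ether next to a para-oxygenated arene, so it can ionise in acid and is open to hydrogenolysis; the free syringyl phenol is easily oxidised; the methyl ester tolerates neither organolithium reagents nor hydride; and any C3 carbonyl intermediate has an acidic C3–H placed β to O1 as a leaving group. Relative configuration is the lesser problem, because trans is the thermodynamic arrangement; the real difficulty is absolute control at two contiguous benzylic centres while two electron-rich arenes are joined. The key step exploits the fact that C2 and C3 are the two carbons of a benzofuran C2=C3 bond: a flat benzofuran can be dearomatised by adding the syringyl carbon C1' to C2 and a carbon electrophile (the future C9) to C3 from opposite faces. The C5 chain is therefore carried as a masked aldehyde and built only after the ring carbons are set.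

## Logic of the disconnections

**21 ⇒ 20.** The two side-chain C–H bonds at Cα and Cβ are removed (Cα=Cβ restored) and the phenolic O–H is exchanged for O–benzyl. One hydrogenation then finishes both tasks, so no separate deprotection is needed. The forward step must saturate the alkene and cleave the O–benzyl bond without hydrogenolysing O1–C2.

**20 ⇒ 18 + 19.** The Cα=Cβ bond is cut. This removes the ester, which would not survive the organolithium and hydride steps, and shrinks the C5 substituent to a formyl group traceable to 1. The olefination must tolerate a free primary alcohol; its geometry is irrelevant because the alkene is hydrogenated.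

**18 ⇒ 17.** The C5 formyl group is masked as a cyclic acetal (two C–O bonds). The mask is needed twice: against n-BuLi in the key step and against hydride when the C3 aldehyde is reduced. The forward hydrolysis must be mild enough to leave O1–C2 and the benzyl ether intact.

**17 ⇒ 15 (through 16).** The C9–OH is traced to a C9 aldehyde and that to the C=C bond of a propenyl group, so two carbons are added back. This turns the hydroxymethyl group into a hydrocarbon branch that needs no protection earlier. The forward cleavage must spare three electron-rich rings, and 16 must be reduced at once because of its acidic C3–H.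

**15 ⇒ 14.** The double bond is moved back to the chain terminus (allyl). Allyl is what a π-allyl electrophile delivers. The forward isomerisation must stop after one position and must not reach C3.

**14 ⇒ 13.** C2–H is replaced by C2–B. Boron is the handle left by the key step. The forward protodeboronation must proceed with retention so that the trans relationship survives.

**13 ⇒ 6 + 9 + 10 (through 11 and 12).** C3–C9 and C2–C1' are cut together and C2=C3 is restored. Two skeletal bonds and both stereocentres collapse into three achiral, flat or acyclic pieces. The forward step must make C3 of the borate attack the allyl electrophile, rather than transfer a boron-bound carbon to palladium, and must do so with enantiofacial control and anti migration.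

**6 ⇒ 5 ⇒ 4 ⇒ 1 + 2 (through 3).** In turn: the acetal C–O bonds, the C2–Si bond, and then O1–C2 and C3–C3a are cut. This reduces the benzofuran to an ortho-iodophenol and a two-carbon alkyne. The forward sequence needs coupling at C–I and a 5-endo-dig closure that leaves C3 unsubstituted.

**9 ⇒ 8 ⇒ 7.** The C1'–B bond and then the O–benzyl bond are cut. The aryl donor reduces to a commercial bromophenol. The protecting group must survive organolithium, fluoride and periodate and fall in the final hydrogenation.

## Other disconnections considered

**Alternative 1:** The cut is O1–C2.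
- Forward key step: the open-chain syringyl phenol A1 has ring A masked as an aryl silyl ether, and its single stereocentre is the future C3. Ag2O would oxidise it at the benzylic CH2 to the para-quinone methide A2. KHF2 would then free the ring A phenoxide, which adds 5-exo-trig to the methide carbon to give A3, one desilylation short of 21.
- In its favour: the closure follows the presumed biogenesis; the ester chain and the free syringyl hydroxyl are already in final form; C2 needs no external control, because the reversible closure should settle trans to the C3 substituent.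
- Against it here: the whole asymmetric problem moves into A1, an isolated benzylic stereocentre that needs its own auxiliary-controlled alkylation or asymmetric hydrogenation and a linear build-up carrying an ester, two silyl ethers and a free phenol. A2 has a doubly activated C3–H next to the methide, so tautomerisation to a conjugated hydroxystyrene would erase the only stereocentre. Ag2O could also attack ring A if the aryl silyl ether is lost early.
- Comparison on structure: Alternative 1 forms the weakest bond of the target last and adds no skeletal carbon in its key step. The chosen plan forms two C–C bonds and both stereocentres from three achiral pieces.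
- Comparison on mechanism: Alternative 1 relies on thermodynamic control, which is secure for trans but silent on absolute configuration. The chosen plan relies on catalyst control plus stereospecific anti addition, untested on benzofurans.
- Comparison on step economy: Alternative 1 is the better on endgame length (one step after its key step against six) and on reliability of the relative configuration. Total step counts should be about equal, with Alternative 1 the more linear.

**Alternative 2:** The cut is C2–C3.
- Forward key step: the aryl diazoacetate A4 would be decomposed by Rh2(S-DOSP)4 or its antipode. The carbenoid at C3 inserts into the benzylic ether C–H, closing the dihydrofuran and giving the cis ester A5.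
- In its favour: carbenoid 1,5-insertion into benzylic ether C–H bonds is an established, highly enantioselective route to cis-2-aryl-2,3-dihydrobenzofuran-3-carboxylates. It closes the ring and sets both centres in one catalytic step, and the C5 bromide is a ready handle for the side chain.
- Against it here: the product is cis, so C3 must be epimerised with base through an ester enolate that has O1 as a β-leaving group; reversible ring opening there would erode C2. The C3 ester must be reduced to CH2OH before the propanoate can be added by a Heck reaction and hydrogenation. A4 requires a diazo transfer and the handling of an energetic intermediate. Oxonium ylide formation at the ether oxygen and attack of the carbenoid on the electron-rich benzyl ring are plausible competitors.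
- Comparison on structure: the two plans are equal in one respect, since both install a C3 carbon branch that must be adjusted afterwards (an ester to reduce against an allyl group to trim).
- Comparison on mechanism: Alternative 2 is clearly the better on precedent, its key step being known chemistry. The chosen plan gives the trans arrangement directly and avoids a base-mediated epimerisation next to a leaving group.
- Comparison on step economy: the totals should be similar, with the chosen plan more convergent.

**Alternative 3:** The cut is C3–C3a, the reverse of a 1,2-aryl shift.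
- Forward key step: the (S)-flavanone A6 would form its enol ether in trimethyl orthoformate with H2SO4. PhI(OAc)2, a trivalent iodine electrophile, adds at C3 anti to the C2 aryl group. Ring A carbon C4a then migrates from C4 to C3 as iodobenzene leaves, and C4 ends as the methyl ester of the trans product A7.
- In its favour: trans is obtained directly; C2 is carried over from the flavanone; flavanones come in two steps from an acetophenone and an aldehyde. On step count Alternative 3 is probably the better.
- Against it here: A6 must be enantioenriched, and flavanones racemise by reversible ring opening, a real concern in H2SO4. Migration of ring B to give an isoflavone and dehydrogenation to a flavone compete more strongly the more electron-rich ring B is, and the pivaloate only partly tempers a syringyl-type ring. The C3 ester must again be reduced and the bromide elaborated.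
- Comparison on structure: Alternative 3 imports C2 from a configurationally fragile precursor. The chosen plan creates C2 and C3 together in the key step.
- Comparison on mechanism: the ring contraction is a known transformation but faces a chemoselectivity problem specific to this ring B. The chosen key step is unproven, but its competing pathway (direct cross-coupling) does not scramble stereochemistry.
- Comparison on step economy: Alternative 3 is shorter; the chosen plan is safer for enantiopurity.

Key step: step 6

Assumption: the sense of induction of a given bisphosphine antipode on a benzofuranyl borate cannot be predicted with confidence; the route is written for whichever antipode of H8-BINAP delivers the (2S,3S) boronate 13.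

Precursor design: the aldehyde is masked as the 5,5-dimethyl-1,3-dioxane, not as a dimethyl acetal. An acyclic acetal of a para-alkoxybenzaldehyde is prone to hydrolyse in aqueous periodate, and the freed aldehyde would then be reduced by NaBH4 in step 9. Nothing else in the borate partners is changed.

Configuration check: 13 to 16 are (2S,3S) and 17 to 21 are (2S,3R). The spatial arrangement is the same throughout; the descriptor at C3 changes only because the CIP priority of its branch changes.

## Steps

Step 1
Reactants: 1 5-iodovanillin (4-hydroxy-3-iodo-5-methoxybenzaldehyde); 2 trimethylsilylacetylene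
Product: 4 7-methoxy-2-(trimethylsilyl)benzofuran-5-carbaldehyde, via alkynylphenol 3 (not isolated)
Conditions: PdCl2(PPh3)2 (2 mol%), CuI (4 mol%), Et3N, DMF, rt then 70 °C
Reagents that add atoms: none
Why: Sonogashira coupling at the aryl C–I bond gives 3, whose acidic para-formyl phenol adds 5-endo-dig to the copper-activated alkyne on warming (heteroannulation), placing silicon at C2 and leaving C3 free.

Step 2
Reactants: 4 7-methoxy-2-(trimethylsilyl)benzofuran-5-carbaldehyde
Product: 5 7-methoxybenzofuran-5-carbaldehyde
Conditions: Bu4NF·3H2O, THF, 0 °C to rt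
Reagents that add atoms: none
Why: Fluoride-induced protodesilylation of a 2-silylbenzofuran; the C2 carbanion equivalent leaves readily from pentacoordinate silicon and is protonated by the water of hydration.

Step 3
Reactants: 5 7-methoxybenzofuran-5-carbaldehyde
Product: 6 2-(7-methoxybenzofuran-5-yl)-5,5-dimethyl-1,3-dioxane
Conditions: 2,2-dimethylpropane-1,3-diol, p-TsOH·H2O (cat.), toluene, reflux, Dean–Stark
Reagents that add atoms: 2,2-dimethylpropane-1,3-diol, CC(C)(CO)CO
Why: Acid-catalysed acetalisation driven by azeotropic removal of water; the cyclic acetal is inert to n-BuLi and far more resistant to adventitious acid than an acyclic one.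

Step 4
Reactants: 7 4-bromo-2,6-dimethoxyphenol
Product: 8 2-(benzyloxy)-5-bromo-1,3-dimethoxybenzene
Conditions: BnBr, K2CO3, DMF, rt
Reagents that add atoms: benzyl bromide, BrCc1ccccc1
Why: Williamson ether synthesis on a phenoxide; the benzyl ether withstands organolithium, fluoride and periodate and is removed in the final hydrogenation.

Step 5
Reactants: 8 2-(benzyloxy)-5-bromo-1,3-dimethoxybenzene
Product: 9 2-(4-benzyloxy-3,5-dimethoxyphenyl)-4,4,5,5-tetramethyl-1,3,2-dioxaborolane
Conditions: B2pin2, PdCl2(dppf) (3 mol%), KOAc, 1,4-dioxane, 90 °C
Reagents that add atoms: bis(pinacolato)diboron, CC1(C)OB(OC1(C)C)B1OC(C)(C)C(C)(C)O1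
Why: Miyaura borylation of an aryl bromide that has no ortho substituent at the reacting carbon; acetate as a weak base prevents onward Suzuki coupling.

Step 6
Reactants: 6 2-(7-methoxybenzofuran-5-yl)-5,5-dimethyl-1,3-dioxane; 9 2-(4-benzyloxy-3,5-dimethoxyphenyl)-4,4,5,5-tetramethyl-1,3,2-dioxaborolane; 10 allyl acetate
Product: 13 2-[(2S,3S)-3-allyl-2-(4-benzyloxy-3,5-dimethoxyphenyl)-5-(5,5-dimethyl-1,3-dioxan-2-yl)-7-methoxy-2,3-dihydrobenzofuran-2-yl]-4,4,5,5-tetramethyl-1,3,2-dioxaborolane, via 2-lithiobenzofuran 11 (not isolated), via lithium borate 12 (not isolated)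
Conditions: n-BuLi (1.05 equiv), THF, −78 °C; then 9, −78 °C to rt; then 10, Pd2(dba)3 (2.5 mol%), H8-BINAP (6 mol%, the enantiomer that gives the (2S,3S) boronate), THF, rt to 40 °C
Reagents that add atoms: none
Why: Proposed new method: C2 deprotonation of 6 and capture of 11 by 9 give the four-coordinate borate 12, whose C2=C3 bond behaves as a boron-activated enol ether; C3 attacks the cationic π-allylpalladium complex formed from 10 on the face away from palladium while the aryl group shifts from boron to C2 antiperiplanar to the incoming allyl carbon (electrophile-induced 1,2-metallate rearrangement), forming C3–C9 and C2–C1' in one event. The closest known reaction type is the Pd-catalysed enantioselective three-component coupling of 2-indolyl boronate complexes with allylic acetates, together with electrophile-triggered 1,2-migrations of 2-furyl and 2-indolyl borates; extension to a benzofuran-2-yl borate is the untested element, oxygen being a weaker π-donor to C3 than nitrogen. No ring is closed; the furan ring is dearomatised. C3 is set by the chiral bisphosphine on palladium, which distinguishes the enantiotopic faces of the planar borate; C2 follows stereospecifically from the anti relationship of migration and allylation, so aryl and allyl end trans and boron ends cis to allyl. The step needs C3 attack to outrun transfer of a boron-bound carbon to palladium (allyl–aryl or allyl–benzofuranyl coupling); the anionic charge that makes unsubstituted C3 the most nucleophilic carbon of 12, an outer-sphere cationic allyl complex and a bulky bisphosphine should favour this. Allyl is symmetrical, so no regiochemical question arises, and the aryl group migrates in preference to a pinacolate oxygen because the B–C(sp2) bond is the better migrating group toward the developing C2 cation. The acetal and the benzyl ether are inert to n-BuLi at −78 °C and to zerovalent palladium.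

Step 7
Reactants: 13 the (2S,3S) tertiary boronate from step 6
Product: 14 2-[(2S,3S)-3-allyl-2-(4-benzyloxy-3,5-dimethoxyphenyl)-7-methoxy-2,3-dihydrobenzofuran-5-yl]-5,5-dimethyl-1,3-dioxane
Conditions: Bu4NF·3H2O (3 equiv), toluene, 45 °C
Reagents that add atoms: none
Why: Fluoride-promoted protodeboronation of a tertiary benzylic boronic ester; the fluoroborate is protonated at carbon by hydrogen-bonded water on the face that boron leaves (SE2, retention), so H takes the place of B and aryl stays trans to allyl.

Step 8
Reactants: 14 the (2S,3S) 3-allyl dihydrobenzofuran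
Product: 15 2-[(2S,3S)-2-(4-benzyloxy-3,5-dimethoxyphenyl)-7-methoxy-3-[(E)-prop-1-enyl]-2,3-dihydrobenzofuran-5-yl]-5,5-dimethyl-1,3-dioxane
Conditions: RuHCl(CO)(PPh3)3 (5 mol%), toluene, 80 °C
Reagents that add atoms: none
Why: Ruthenium hydride-catalysed alkene isomerisation by insertion and β-hydride elimination; the terminal alkene inserts far faster than the resulting 1,2-disubstituted one, and a second shift would need the metal next to the hindered tertiary C3, so the reaction should stop at the propenyl stage if followed closely.

Step 9
Reactants: 15 the (2S,3S) 3-propenyl dihydrobenzofuran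
Product: 17 [(2S,3R)-2-(4-benzyloxy-3,5-dimethoxyphenyl)-5-(5,5-dimethyl-1,3-dioxan-2-yl)-7-methoxy-2,3-dihydrobenzofuran-3-yl]methanol, via C3 aldehyde 16 (not isolated)
Conditions: OsO4 (2 mol%), NaIO4 (4 equiv), 2,6-lutidine (2 equiv), 1,4-dioxane/H2O (3:1), 0 °C to rt; extractive work-up; then NaBH4, MeOH, 0 °C
Reagents that add atoms: osmium tetroxide, O=[Os](=O)(=O)=O (source of the new C9 oxygen; re-oxidised by sodium periodate, [Na+].[O-]I(=O)(=O)=O)
Why: Lemieux–Johnson cleavage removes the two outer carbons of the propenyl group, with lutidine as buffer to protect the acetal; the crude aldehyde is reduced at once by borohydride, so its acidic C3–H has little time to epimerise, and the acetal keeps the C5 carbon out of the reduction.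

Step 10
Reactants: 17 the (2S,3R) hydroxymethyl acetal
Product: 18 (2S,3R)-2-(4-benzyloxy-3,5-dimethoxyphenyl)-3-(hydroxymethyl)-7-methoxy-2,3-dihydrobenzofuran-5-carbaldehyde
Conditions: 1 M HCl, THF, rt
Reagents that add atoms: water, O
Why: Acid hydrolysis of an aryl acetal activated by the para oxygen O1; should dilute acid reversibly ionise O1–C2, reclosure favours the trans isomer already present.

Step 11
Reactants: 18 the (2S,3R) hydroxy aldehyde; 19 methyl (triphenylphosphoranylidene)acetate
Product: 20 methyl (E)-3-[(2S,3R)-2-(4-benzyloxy-3,5-dimethoxyphenyl)-3-(hydroxymethyl)-7-methoxy-2,3-dihydrobenzofuran-5-yl]prop-2-enoate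
Conditions: toluene, 80 °C
Reagents that add atoms: none
Why: Wittig olefination with a stabilised ylide under neutral conditions, tolerant of the free primary alcohol; it should favour the E alkene, and the geometry is irrelevant to the next step.

Step 12
Reactants: 20 the (2S,3R) benzyl-protected cinnamate
Product: 21 methyl 3-[(2S,3R)-3-(hydroxymethyl)-2-(4-hydroxy-3,5-dimethoxyphenyl)-7-methoxy-2,3-dihydrobenzofuran-5-yl]propanoate (CNP0362206.1)
Conditions: H2 (1 atm), 10% Pd/C, EtOAc/MeOH, rt
Reagents that add atoms: none
Why: Heterogeneous hydrogenation saturates the conjugated alkene and cleaves the aryl benzyl ether in one operation; at ambient pressure in a neutral solvent the O1–C2 bond of 2-aryl-2,3-dihydrobenzofurans is normally retained.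

## Compound list

1 | 5-iodovanillin (4-hydroxy-3-iodo-5-methoxybenzaldehyde) | COc1cc(C=O)cc(I)c1O | starting material
2 | trimethylsilylacetylene | C#C[Si](C)(C)C | starting material
3 | 4-hydroxy-3-methoxy-5-[(trimethylsilyl)ethynyl]benzaldehyde | COc1cc(C=O)cc(C#C[Si](C)(C)C)c1O | intermediate (not isolated)
4 | 7-methoxy-2-(trimethylsilyl)benzofuran-5-carbaldehyde | COc1cc(C=O)cc2cc([Si](C)(C)C)oc12 | intermediate
5 | 7-methoxybenzofuran-5-carbaldehyde | COc1cc(C=O)cc2ccoc12 | intermediate
6 | 2-(7-methoxybenzofuran-5-yl)-5,5-dimethyl-1,3-dioxane | COc1cc(C2OCC(C)(C)CO2)cc2ccoc12 | intermediate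
7 | 4-bromo-2,6-dimethoxyphenol | COc1cc(Br)cc(OC)c1O | starting material
8 | 2-(benzyloxy)-5-bromo-1,3-dimethoxybenzene | COc1cc(Br)cc(OC)c1OCc1ccccc1 | intermediate
9 | 2-(4-benzyloxy-3,5-dimethoxyphenyl)-4,4,5,5-tetramethyl-1,3,2-dioxaborolane | COc1cc(B2OC(C)(C)C(C)(C)O2)cc(OC)c1OCc1ccccc1 | intermediate
10 | allyl acetate | C=CCOC(C)=O | starting material
11 | [5-(5,5-dimethyl-1,3-dioxan-2-yl)-7-methoxybenzofuran-2-yl]lithium | [Li]c1cc2cc(C3OCC(C)(C)CO3)cc(OC)c2o1 | intermediate (not isolated)
12 | lithium (4-benzyloxy-3,5-dimethoxyphenyl)[5-(5,5-dimethyl-1,3-dioxan-2-yl)-7-methoxybenzofuran-2-yl](pinacolato)borate | [Li+].COc1cc(C2OCC(C)(C)CO2)cc2cc([B-]3(c4cc(OC)c(OCc5ccccc5)c(OC)c4)OC(C)(C)C(C)(C)O3)oc12 | intermediate (not isolated)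
13 | 2-[(2S,3S)-3-allyl-2-(4-benzyloxy-3,5-dimethoxyphenyl)-5-(5,5-dimethyl-1,3-dioxan-2-yl)-7-methoxy-2,3-dihydrobenzofuran-2-yl]-4,4,5,5-tetramethyl-1,3,2-dioxaborolane (aryl trans to allyl) | CC1(C)COC(OC1)c1cc(OC)c2c(c1)[C@H](CC=C)[C@@](B3OC(C)(C)C(C)(C)O3)(c1cc(OC)c(OCc3ccccc3)c(OC)c1)O2 | intermediate
14 | 2-[(2S,3S)-3-allyl-2-(4-benzyloxy-3,5-dimethoxyphenyl)-7-methoxy-2,3-dihydrobenzofuran-5-yl]-5,5-dimethyl-1,3-dioxane | CC1(C)COC(OC1)c1cc(OC)c2c(c1)[C@H](CC=C)[C@@H](c1cc(OC)c(OCc3ccccc3)c(OC)c1)O2 | intermediate
15 | 2-[(2S,3S)-2-(4-benzyloxy-3,5-dimethoxyphenyl)-7-methoxy-3-[(E)-prop-1-enyl]-2,3-dihydrobenzofuran-5-yl]-5,5-dimethyl-1,3-dioxane | CC1(C)COC(OC1)c1cc(OC)c2c(c1)[C@H](/C=C/C)[C@@H](c1cc(OC)c(OCc3ccccc3)c(OC)c1)O2 | intermediate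
16 | (2S,3S)-2-(4-benzyloxy-3,5-dimethoxyphenyl)-5-(5,5-dimethyl-1,3-dioxan-2-yl)-7-methoxy-2,3-dihydrobenzofuran-3-carbaldehyde | CC1(C)COC(OC1)c1cc(OC)c2c(c1)[C@H](C=O)[C@@H](c1cc(OC)c(OCc3ccccc3)c(OC)c1)O2 | intermediate (not isolated)
17 | [(2S,3R)-2-(4-benzyloxy-3,5-dimethoxyphenyl)-5-(5,5-dimethyl-1,3-dioxan-2-yl)-7-methoxy-2,3-dihydrobenzofuran-3-yl]methanol | CC1(C)COC(OC1)c1cc(OC)c2c(c1)[C@H](CO)[C@@H](c1cc(OC)c(OCc3ccccc3)c(OC)c1)O2 | intermediate
18 | (2S,3R)-2-(4-benzyloxy-3,5-dimethoxyphenyl)-3-(hydroxymethyl)-7-methoxy-2,3-dihydrobenzofuran-5-carbaldehyde | O=Cc1cc(OC)c2c(c1)[C@H](CO)[C@@H](c1cc(OC)c(OCc3ccccc3)c(OC)c1)O2 | intermediate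
19 | methyl (triphenylphosphoranylidene)acetate | COC(=O)C=P(c1ccccc1)(c1ccccc1)c1ccccc1 | starting material
20 | methyl (E)-3-[(2S,3R)-2-(4-benzyloxy-3,5-dimethoxyphenyl)-3-(hydroxymethyl)-7-methoxy-2,3-dihydrobenzofuran-5-yl]prop-2-enoate | COC(=O)/C=C/c1cc(OC)c2c(c1)[C@H](CO)[C@@H](c1cc(OC)c(OCc3ccccc3)c(OC)c1)O2 | intermediate
21 | methyl 3-[(2S,3R)-3-(hydroxymethyl)-2-(4-hydroxy-3,5-dimethoxyphenyl)-7-methoxy-2,3-dihydrobenzofuran-5-yl]propanoate | COC(=O)CCc1cc(OC)c2c(c1)[C@H](CO)[C@@H](c1cc(OC)c(O)c(OC)c1)O2 | target

## Step count and least certain steps

Total step count: 12. Longest linear sequence: 10 steps (steps 1, 2, 3, 6, 7, 8, 9, 10, 11, 12 from 1); the boronate branch (steps 4 and 5) joins at step 6.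

**Step 6 (key step, the one step proposed as a new method).**
- Most likely failure: transfer of a boron-bound carbon from the borate to palladium, giving plain cross-coupling without dearomatisation, or slow and poorly face-selective attack at C3. The cause is that benzofuran oxygen donates less electron density to C3 than indole nitrogen does.
- Fallback, known reactions only; it sets out from 6 and 8 and comes back at 17. Lithiation of 6 to 11 as before and transmetallation with ZnCl2 give the arylzinc chloride F1. Negishi coupling with 8 (Pd(PPh3)4, THF, 60 °C) gives the 2-arylbenzofuran F2. NBS bromination at the enol-ether-like C3 gives the 3-bromide F3. Pd-catalysed methoxycarbonylation (Pd(OAc)2, Xantphos, CO, MeOH, Et3N) gives the methyl benzofuran-3-carboxylate F4. Reduction with Mg in MeOH saturates C2=C3 and equilibrates at C3 to the racemic trans ester F5. LiAlH4 reduction then gives racemic 17, which is resolved on a chiral stationary phase; the unwanted enantiomer F6 is set aside and 17 re-enters at step 10. This fallback gives up catalytic enantiocontrol in exchange for reliability.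

**Step 7.**
- Most likely failure: loss of configurational fidelity at C2. If the C–B bond cleaves to a free α-oxy benzylic carbanion, protonation from the face remote from the C3 substituent would lead into the cis series. Slow cleavage at a hindered, electron-rich tertiary centre is the second concern.
- Fallback; it sets out from 13 and comes back at 14. Kinetic control at C2 is abandoned: any protodeboronation outcome is accepted, including the cis C2 epimer F7. The mixture is then equilibrated with CF3CO2H in dry CH2Cl2 at 0 °C. O1–C2 opens reversibly to the para-alkoxybenzyl cation and recloses to the thermodynamically preferred trans isomer 14; the cyclic acetal is tolerated in the absence of water, and C3, set in step 6, is not involved.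

**Step 8.**
- Most likely failure: migration of the double bond past the propenyl stage into conjugation with ring A and on into the ring, where aromatisation to a benzofuran would erase both stereocentres.
- Fallback; it sets out from 14 and comes back at 17, with no metal hydride involved. Lemieux–Johnson cleavage of the terminal alkene gives the homologous aldehyde F8. TBSOTf and Et3N convert it into the silyl enol ether F9; enolisation can only involve the CH2 group, so C3 is untouched. Lemieux–Johnson cleavage of the enol double bond then gives 16, which is reduced with NaBH4 to 17 as in step 9.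

**Step 9.**
- Most likely failure: epimerisation at C3, or reversible E1cB opening of O1–C2, while the α-aryl aldehyde waits during the slow osmylation.
- Fallback; it sets out from 15 and comes back at 17. Osmylation is separated from cleavage: OsO4 (cat.) with NMO in acetone/water gives the stable vicinal diol F10. Pb(OAc)4 in CH2Cl2 at −20 °C cleaves it within minutes, and NaBH4 in MeOH is added to the cold mixture so that 16 is reduced as it forms.

**Step 12.**
- Most likely failure: hydrogenolytic opening of the benzylic O1–C2 bond once the syringyl phenol has been freed.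
- Fallback; it sets out from 20 and comes back at 21. The two tasks are split: homogeneous hydrogenation with RhCl(PPh3)3 and H2 in benzene/EtOH reduces only the alkene, giving the saturated benzyl ether F11. Transfer hydrogenolysis with 10% Pd/C and cyclohexa-1,4-diene in EtOH at rt, with a limited hydrogen supply, then removes the benzyl group to give 21.

## Further compounds

F1 | step 6 | chloro[5-(5,5-dimethyl-1,3-dioxan-2-yl)-7-methoxybenzofuran-2-yl]zinc | Cl[Zn]c1cc2cc(C3OCC(C)(C)CO3)cc(OC)c2o1
F2 | step 6 | 2-[2-(4-benzyloxy-3,5-dimethoxyphenyl)-7-methoxybenzofuran-5-yl]-5,5-dimethyl-1,3-dioxane | COc1cc(C2OCC(C)(C)CO2)cc2cc(-c3cc(OC)c(OCc4ccccc4)c(OC)c3)oc12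
F3 | step 6 | 2-[2-(4-benzyloxy-3,5-dimethoxyphenyl)-3-bromo-7-methoxybenzofuran-5-yl]-5,5-dimethyl-1,3-dioxane | COc1cc(C2OCC(C)(C)CO2)cc2c(Br)c(-c3cc(OC)c(OCc4ccccc4)c(OC)c3)oc12
F4 | step 6 | methyl 2-(4-benzyloxy-3,5-dimethoxyphenyl)-5-(5,5-dimethyl-1,3-dioxan-2-yl)-7-methoxybenzofuran-3-carboxylate | COC(=O)c1c(-c2cc(OC)c(OCc3ccccc3)c(OC)c2)oc2c(OC)cc(C3OCC(C)(C)CO3)cc12
F5 | step 6 | methyl trans-2-(4-benzyloxy-3,5-dimethoxyphenyl)-5-(5,5-dimethyl-1,3-dioxan-2-yl)-7-methoxy-2,3-dihydrobenzofuran-3-carboxylate (racemate; the (2S,3S) enantiomer is drawn) | CC1(C)COC(OC1)c1cc(OC)c2c(c1)[C@H](C(=O)OC)[C@@H](c1cc(OC)c(OCc3ccccc3)c(OC)c1)O2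
F6 | step 6 | [(2R,3S)-2-(4-benzyloxy-3,5-dimethoxyphenyl)-5-(5,5-dimethyl-1,3-dioxan-2-yl)-7-methoxy-2,3-dihydrobenzofuran-3-yl]methanol (enantiomer of 17) | CC1(C)COC(OC1)c1cc(OC)c2c(c1)[C@@H](CO)[C@H](c1cc(OC)c(OCc3ccccc3)c(OC)c1)O2
F7 | step 7 | 2-[(2R,3S)-3-allyl-2-(4-benzyloxy-3,5-dimethoxyphenyl)-7-methoxy-2,3-dihydrobenzofuran-5-yl]-5,5-dimethyl-1,3-dioxane (cis C2 epimer of 14) | CC1(C)COC(OC1)c1cc(OC)c2c(c1)[C@H](CC=C)[C@H](c1cc(OC)c(OCc3ccccc3)c(OC)c1)O2
F8 | step 8 | 2-[(2S,3S)-2-(4-benzyloxy-3,5-dimethoxyphenyl)-5-(5,5-dimethyl-1,3-dioxan-2-yl)-7-methoxy-2,3-dihydrobenzofuran-3-yl]acetaldehyde | CC1(C)COC(OC1)c1cc(OC)c2c(c1)[C@H](CC=O)[C@@H](c1cc(OC)c(OCc3ccccc3)c(OC)c1)O2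
F9 | step 8 | 2-[(2S,3S)-2-(4-benzyloxy-3,5-dimethoxyphenyl)-3-[2-(tert-butyldimethylsilyloxy)ethenyl]-7-methoxy-2,3-dihydrobenzofuran-5-yl]-5,5-dimethyl-1,3-dioxane (alkene geometry not specified) | CC1(C)COC(OC1)c1cc(OC)c2c(c1)[C@H](C=CO[Si](C)(C)C(C)(C)C)[C@@H](c1cc(OC)c(OCc3ccccc3)c(OC)c1)O2
F10 | step 9 | 1-[(2S,3R)-2-(4-benzyloxy-3,5-dimethoxyphenyl)-5-(5,5-dimethyl-1,3-dioxan-2-yl)-7-methoxy-2,3-dihydrobenzofuran-3-yl]propane-1,2-diol (carbinol configurations not specified) | CC1(C)COC(OC1)c1cc(OC)c2c(c1)[C@H](C(O)C(C)O)[C@@H](c1cc(OC)c(OCc3ccccc3)c(OC)c1)O2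
F11 | step 12 | methyl 3-[(2S,3R)-2-(4-benzyloxy-3,5-dimethoxyphenyl)-3-(hydroxymethyl)-7-methoxy-2,3-dihydrobenzofuran-5-yl]propanoate | COC(=O)CCc1cc(OC)c2c(c1)[C@H](CO)[C@@H](c1cc(OC)c(OCc3ccccc3)c(OC)c1)O2
A1 | alternative 1 | methyl 3-{4-(tert-butyldimethylsilyloxy)-3-[(2R)-1-(tert-butyldimethylsilyloxy)-3-(4-hydroxy-3,5-dimethoxyphenyl)propan-2-yl]-5-methoxyphenyl}propanoate | COC(=O)CCc1cc(OC)c(O[Si](C)(C)C(C)(C)C)c(c1)[C@H](CO[Si](C)(C)C(C)(C)C)Cc1cc(OC)c(O)c(OC)c1
A2 | alternative 1 | methyl 3-{4-(tert-butyldimethylsilyloxy)-3-[(2R)-1-(tert-butyldimethylsilyloxy)-3-(3,5-dimethoxy-4-oxocyclohexa-2,5-dien-1-ylidene)propan-2-yl]-5-methoxyphenyl}propanoate | COC(=O)CCc1cc(OC)c(O[Si](C)(C)C(C)(C)C)c(c1)[C@H](CO[Si](C)(C)C(C)(C)C)C=C1C=C(OC)C(=O)C(OC)=C1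
A3 | alternative 1 | methyl 3-[(2S,3R)-3-(tert-butyldimethylsilyloxymethyl)-2-(4-hydroxy-3,5-dimethoxyphenyl)-7-methoxy-2,3-dihydrobenzofuran-5-yl]propanoate | COC(=O)CCc1cc(OC)c2c(c1)[C@H](CO[Si](C)(C)C(C)(C)C)[C@@H](c1cc(OC)c(O)c(OC)c1)O2
A4 | alternative 2 | methyl 2-{2-[(4-benzyloxy-3,5-dimethoxyphenyl)methoxy]-5-bromo-3-methoxyphenyl}-2-diazoacetate | COC(=O)C(=[N+]=[N-])c1cc(Br)cc(OC)c1OCc1cc(OC)c(OCc2ccccc2)c(OC)c1
A5 | alternative 2 | methyl (2S,3R)-2-(4-benzyloxy-3,5-dimethoxyphenyl)-5-bromo-7-methoxy-2,3-dihydrobenzofuran-3-carboxylate (cis) | Brc1cc(OC)c2c(c1)[C@@H](C(=O)OC)[C@@H](c1cc(OC)c(OCc3ccccc3)c(OC)c1)O2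
A6 | alternative 3 | (2S)-6-bromo-8-methoxy-2-(3,5-dimethoxy-4-pivaloyloxyphenyl)chroman-4-one | O=C1C[C@@H](c2cc(OC)c(OC(=O)C(C)(C)C)c(OC)c2)Oc2c(OC)cc(Br)cc12
A7 | alternative 3 | methyl (2S,3S)-5-bromo-7-methoxy-2-(3,5-dimethoxy-4-pivaloyloxyphenyl)-2,3-dihydrobenzofuran-3-carboxylate (trans) | Brc1cc(OC)c2c(c1)[C@H](C(=O)OC)[C@@H](c1cc(OC)c(OC(=O)C(C)(C)C)c(OC)c1)O2
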